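**Strategy**

The target is unravelled at the C1–C6 and C1′–C6′ bonds of its two cyclohexene end rings (ring A and ring B; carotenoid numbering, C1 = gem-dimethyl carbon). The key step exploits that each ring, with its tetrasubstituted C5=C6 alkene next to the 2-substituted C2, is the cyclase product of a C1=C16 isopropenyl terminus and a C5=C6 chain alkene: one enzymatic operation on the acyclic isomer closes both rings without touching C2 or C2′. The precursor is all-E (2R,2′R)-flavuxanthin, the free C50 diol, built by double Wittig reaction of a limonene-derived C20 hydroxy phosphonium salt with the C10 trienedial.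

Key step: step 11

Remark: C4 of (R)-limonene becomes C2 of the carotenoid with unchanged spatial arrangement and unchanged CIP order (isopropenyl or C1 > hydroxybutenyl arm > C3 > H), so (R)-limonene leads to the (2R,2′R) series and the given structures need no correction; the cyclase is assumed to be available as a membrane preparation from a recombinant host expressing the lbtBC genes of Dietzia sp., and the side-arm hydroxyls are left free from step 8 on because the enzyme's substrate is the free diol.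

**Route**

Step 1
Reactants: 1 (R)-(+)-limonene
Product: 4 (5R)-7,7-dimethoxy-5-(prop-1-en-2-yl)heptan-2-one, via methoxy hydroperoxide aldehyde 2 (not isolated), via methoxy hydroperoxide acetal 3 (not isolated)
Conditions: O3 (1.0 equiv), CH2Cl2/MeOH, −78 °C; p-TsOH·H2O (cat.), rt; NaHCO3; Me2S, rt
Reagents that add atoms: ozone, [O-][O+]=O; methanol, CO
Why: Terminus-differentiating ozonolysis, in which ozone should attack the electron-rich trisubstituted ring alkene before the 1,1-disubstituted isopropenyl group, the carbonyl oxide on the more substituted carbon is trapped by methanol, the released aldehyde is acetalised under acid and Me2S reduces the methoxy hydroperoxide to the methyl ketone, all without involving the stereocentre (C4 of limonene, later C2).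

Step 2
Reactants: 4 (5R)-7,7-dimethoxy-5-(prop-1-en-2-yl)heptan-2-one; 5 triethyl phosphonoacetate
Product: 6 ethyl (2E,6R)-8,8-dimethoxy-3-methyl-6-(prop-1-en-2-yl)oct-2-enoate
Conditions: NaH, THF, 0 °C to 60 °C; silica gel chromatography to remove the 2Z isomer
Reagents that add atoms: none
Why: Horner–Wadsworth–Emmons olefination of the methyl ketone, where reversible adduct formation should favour the E trisubstituted enoate (the later C5=C6 bond) and the minor Z isomer is removed here, while the acetal and the isopropenyl group are inert to the base.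

Step 3
Reactants: 6 ethyl (2E,6R)-8,8-dimethoxy-3-methyl-6-(prop-1-en-2-yl)oct-2-enoate
Product: 7 (2E,6R)-8,8-dimethoxy-3-methyl-6-(prop-1-en-2-yl)oct-2-en-1-ol
Conditions: i-Bu2AlH (2.2 equiv), CH2Cl2, −78 °C; aq. potassium sodium tartrate
Reagents that add atoms: none
Why: Ester reduction by 1,2-hydride delivery from i-Bu2AlH should stop cleanly at the allylic alcohol and leave acetal and alkenes untouched.

Step 4
Reactants: 7 (2E,6R)-8,8-dimethoxy-3-methyl-6-(prop-1-en-2-yl)oct-2-en-1-ol
Product: 8 (2E,6R)-8,8-dimethoxy-3-methyl-6-(prop-1-en-2-yl)oct-2-enal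
Conditions: activated MnO2 (excess), CH2Cl2, rt
Reagents that add atoms: none
Why: Allylic oxidation with MnO2 is selective for the allylic alcohol and neutral, so the E geometry and the acetal should be preserved.

Step 5
Reactants: 8 (2E,6R)-8,8-dimethoxy-3-methyl-6-(prop-1-en-2-yl)oct-2-enal; 9 ethyl (2E)-4-(diethoxyphosphoryl)-3-methylbut-2-enoate (commercial E/Z mixture usable)
Product: 10 ethyl (2E,4E,6E,10R)-12,12-dimethoxy-3,7-dimethyl-10-(prop-1-en-2-yl)dodeca-2,4,6-trienoate
Conditions: LiN(SiMe3)2 (slightly less than 9), THF, −78 °C to 0 °C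
Reagents that add atoms: none
Why: Vinylogous Horner–Wadsworth–Emmons olefination, as in retinoid chain extension, should form C7=C8 as the E alkene and give the E geometry at C9=C10 because the γ-anion equilibrates, and the enal geometry is kept because no free base remains.

Step 6
Reactants: 10 ethyl (2E,4E,6E,10R)-12,12-dimethoxy-3,7-dimethyl-10-(prop-1-en-2-yl)dodeca-2,4,6-trienoate
Product: 11 ethyl (2E,4E,6E,10R)-3,7-dimethyl-12-oxo-10-(prop-1-en-2-yl)dodeca-2,4,6-trienoate
Conditions: p-TsOH·H2O (cat.), acetone/H2O, rt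
Reagents that add atoms: water, O
Why: Acid-catalysed acetal hydrolysis in wet acetone is mild enough for the conjugated trienoate and the isopropenyl group, and the stereocentre is β to the new carbonyl and cannot epimerise.

Step 7
Reactants: 11 ethyl (2E,4E,6E,10R)-3,7-dimethyl-12-oxo-10-(prop-1-en-2-yl)dodeca-2,4,6-trienoate; 12 ethyl 2-(triphenylphosphoranylidene)propanoate
Product: 13 diethyl (2E,4E,6E,10R,12E)-3,7,13-trimethyl-10-(prop-1-en-2-yl)tetradeca-2,4,6,12-tetraenedioate
Conditions: CH2Cl2, rt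
Reagents that add atoms: none
Why: Wittig reaction of the stabilised α-methyl ylide with the unhindered aliphatic aldehyde should give the E trisubstituted enoate of the side arm and does not touch the trienoate.

Step 8
Reactants: 13 diethyl (2E,4E,6E,10R,12E)-3,7,13-trimethyl-10-(prop-1-en-2-yl)tetradeca-2,4,6,12-tetraenedioate
Product: 14 (2E,4E,6E,10R,12E)-3,7,13-trimethyl-10-(prop-1-en-2-yl)tetradeca-2,4,6,12-tetraene-1,14-diol
Conditions: i-Bu2AlH (4.5 equiv), CH2Cl2, −78 °C; aq. potassium sodium tartrate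
Reagents that add atoms: none
Why: Ester reduction of both conjugated esters in 1,2-fashion should give the two primary allylic alcohols, with a neutral work-up because the trienol ionises easily.

Step 9
Reactants: 14 (2E,4E,6E,10R,12E)-3,7,13-trimethyl-10-(prop-1-en-2-yl)tetradeca-2,4,6,12-tetraene-1,14-diol
Product: 15 [(2E,4E,6E,10R,12E)-14-hydroxy-3,7,13-trimethyl-10-(prop-1-en-2-yl)tetradeca-2,4,6,12-tetraen-1-yl]triphenylphosphonium bromide
Conditions: PPh3·HBr (1.0 equiv), MeOH, 0 °C to rt, dark, Ar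
Reagents that add atoms: triphenylphosphine hydrobromide, [Br-].[PH+](c1ccccc1)(c1ccccc1)c1ccccc1
Why: Phosphonium salt formation by ionisation of an allylic alcohol should be selective because only the C11 hydroxyl leaves as a heptatrienyl cation delocalised over C5 to C11, which PPh3 captures at the unhindered C11 terminus, whereas the isolated side-arm allylic alcohol would give only a simple allyl cation and stays intact, as less ionisable hydroxyls do in hydroxylated carotenoid end-group salts.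

Step 10
Reactants: 15 [(2E,4E,6E,10R,12E)-14-hydroxy-3,7,13-trimethyl-10-(prop-1-en-2-yl)tetradeca-2,4,6,12-tetraen-1-yl]triphenylphosphonium bromide (2.2 equiv); 16 (2E,4E,6E)-2,7-dimethylocta-2,4,6-trienedial
Product: 19 (2R,2′R)-all-E-flavuxanthin, via phosphonium ylide 17 (not isolated), via C30 hydroxy aldehyde 18 (not isolated)
Conditions: NaOMe, MeOH/CH2Cl2, 0 °C to rt; then heptane, reflux, Ar, dark; crystallisation
Reagents that add atoms: none
Why: Twofold Wittig reaction of the polyenyl ylide with the C10 dialdehyde forms C11=C12 and C11′=C12′ with the free hydroxyls tolerated, and any hindered 11Z or 11′Z isomers should revert on heating to the all-E polyene, which is expected to crystallise.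

Step 11
Reactants: 19 (2R,2′R)-all-E-flavuxanthin
Product: 21 (2R,2′R)-2,2′-bis[(2E)-4-hydroxy-3-methylbut-2-en-1-yl]-β,β-carotene, via monocyclic carotenoid 20 (not isolated)
Conditions: two-subunit C50 carotenoid β-cyclase of Dietzia sp. (lbtBC gene products, membrane fraction from recombinant E. coli), Tween 80 micelles, Tris-HCl pH 7.5, 30 °C, Ar, dark; CHCl3/MeOH extraction, chromatography, recycling of 19 and 20
Reagents that add atoms: none
Why: The cyclase protonates C16 of a terminal C1=C16 alkene, the tertiary C1 cation is trapped by C6 of the C5=C6 alkene and the resulting C5 cation loses H-6, a net isomerisation that this enzyme family performs on flavuxanthin in the biosynthesis of the pigment and that parallels the lycopene to β-carotene cyclisation. Ring A and ring B each close by a 6-endo-trig cation–olefin attack (C1 on C6), first at one end to give monocyclic 20 and then at the other. No stereocentre is created, since C1 becomes the gem-dimethyl carbon and C6 ends as an sp2 carbon, and C2 and C2′ remain spectators with the R configuration brought from limonene. The step needs protonation at the isopropenyl groups instead of the polyene or the side-arm alkenes, exclusive C1–C6 closure and loss of H-6 and not H-4 or H-18, all of which the active site should impose on its native all-E (2R,2′R) substrate, whereas mineral or Lewis acids would not discriminate. The open question is delivery of an externally supplied, water-insoluble and oxygen-sensitive substrate to a membrane enzyme, which is why micellar dosing, exclusion of light and air, and recycling of partly converted material are planned.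

**Compound list**

1 | (R)-(+)-limonene | CC1=CC[C@@H](CC1)C(C)=C | starting material
2 | (3R)-6-hydroperoxy-6-methoxy-3-(prop-1-en-2-yl)heptanal (C6 epimers) | CC(OC)(OO)CC[C@H](CC=O)C(C)=C | intermediate
3 | (5R)-2-hydroperoxy-2,7,7-trimethoxy-5-(prop-1-en-2-yl)heptane (C2 epimers) | CC(OC)(OO)CC[C@H](CC(OC)OC)C(C)=C | intermediate
4 | (5R)-7,7-dimethoxy-5-(prop-1-en-2-yl)heptan-2-one | CC(=O)CC[C@H](CC(OC)OC)C(C)=C | intermediate
5 | triethyl phosphonoacetate | CCOC(=O)CP(=O)(OCC)OCC | starting material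
6 | ethyl (2E,6R)-8,8-dimethoxy-3-methyl-6-(prop-1-en-2-yl)oct-2-enoate | CCOC(=O)/C=C(\C)CC[C@H](CC(OC)OC)C(C)=C | intermediate
7 | (2E,6R)-8,8-dimethoxy-3-methyl-6-(prop-1-en-2-yl)oct-2-en-1-ol | OC/C=C(\C)CC[C@H](CC(OC)OC)C(C)=C | intermediate
8 | (2E,6R)-8,8-dimethoxy-3-methyl-6-(prop-1-en-2-yl)oct-2-enal | O=C/C=C(\C)CC[C@H](CC(OC)OC)C(C)=C | intermediate
9 | ethyl (2E)-4-(diethoxyphosphoryl)-3-methylbut-2-enoate | CCOC(=O)/C=C(\C)CP(=O)(OCC)OCC | starting material
10 | ethyl (2E,4E,6E,10R)-12,12-dimethoxy-3,7-dimethyl-10-(prop-1-en-2-yl)dodeca-2,4,6-trienoate | CCOC(=O)/C=C(C)/C=C/C=C(\C)CC[C@H](CC(OC)OC)C(C)=C | intermediate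
11 | ethyl (2E,4E,6E,10R)-3,7-dimethyl-12-oxo-10-(prop-1-en-2-yl)dodeca-2,4,6-trienoate | CCOC(=O)/C=C(C)/C=C/C=C(\C)CC[C@H](CC=O)C(C)=C | intermediate
12 | ethyl 2-(triphenylphosphoranylidene)propanoate | CCOC(=O)C(C)=P(c1ccccc1)(c1ccccc1)c1ccccc1 | starting material
13 | diethyl (2E,4E,6E,10R,12E)-3,7,13-trimethyl-10-(prop-1-en-2-yl)tetradeca-2,4,6,12-tetraenedioate | CCOC(=O)/C=C(C)/C=C/C=C(\C)CC[C@H](C/C=C(\C)C(=O)OCC)C(C)=C | intermediate
14 | (2E,4E,6E,10R,12E)-3,7,13-trimethyl-10-(prop-1-en-2-yl)tetradeca-2,4,6,12-tetraene-1,14-diol | OC/C=C(C)/C=C/C=C(\C)CC[C@H](C/C=C(\C)CO)C(C)=C | intermediate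
15 | [(2E,4E,6E,10R,12E)-14-hydroxy-3,7,13-trimethyl-10-(prop-1-en-2-yl)tetradeca-2,4,6,12-tetraen-1-yl]triphenylphosphonium bromide | c1ccccc1[P+](c1ccccc1)(c1ccccc1)C/C=C(C)/C=C/C=C(\C)CC[C@H](C/C=C(\C)CO)C(C)=C.[Br-] | intermediate
16 | (2E,4E,6E)-2,7-dimethylocta-2,4,6-trienedial | O=C/C(C)=C/C=C/C=C(C)/C=O | starting material
17 | [(2E,4E,6E,10R,12E)-14-hydroxy-3,7,13-trimethyl-10-(prop-1-en-2-yl)tetradeca-2,4,6,12-tetraen-1-ylidene]triphenylphosphorane | c1ccccc1P(c1ccccc1)(c1ccccc1)=C/C=C(C)/C=C/C=C(\C)CC[C@H](C/C=C(\C)CO)C(C)=C | intermediate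
18 | (2E,4E,6E,8E,10E,12E,14E,18R,20E)-22-hydroxy-2,7,11,15,21-pentamethyl-18-(prop-1-en-2-yl)docosa-2,4,6,8,10,12,14,20-octaenal | O=C/C(C)=C/C=C/C=C(C)/C=C/C=C(C)/C=C/C=C(C)/CC[C@H](C/C=C(\C)CO)C(C)=C | intermediate
19 | (2R,2′R)-all-E-flavuxanthin, 2,2′-bis[(2E)-4-hydroxy-3-methylbut-2-en-1-yl]-1,16,1′,16′-tetradehydro-1,2,1′,2′-tetrahydro-ψ,ψ-carotene | C=C(C)[C@@H](C/C=C(\C)CO)CC/C(C)=C/C=C/C(C)=C/C=C/C(C)=C/C=C/C=C(C)/C=C/C=C(C)/C=C/C=C(C)/CC[C@H](C/C=C(\C)CO)C(C)=C | intermediate
20 | (2R,2′R)-2,2′-bis[(2E)-4-hydroxy-3-methylbut-2-en-1-yl]-1′,16′-didehydro-1′,2′-dihydro-β,ψ-carotene (ring A closed, other end acyclic) | CC1=C(/C=C/C(C)=C/C=C/C(C)=C/C=C/C=C(C)/C=C/C=C(C)/C=C/C=C(C)/CC[C@H](C/C=C(\C)CO)C(C)=C)C(C)(C)[C@@H](C/C=C(\C)CO)CC1 | intermediate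
21 | (2R,2′R)-2,2′-bis[(2E)-4-hydroxy-3-methylbut-2-en-1-yl]-β,β-carotene | CC1=C(/C=C/C(C)=C/C=C/C(C)=C/C=C/C=C(C)/C=C/C=C(C)/C=C/C2=C(C)CC[C@H](C/C=C(\C)CO)C2(C)C)C(C)(C)[C@@H](C/C=C(\C)CO)CC1 | target

**Step count and risks**

Total step count: 11. Longest linear sequence: 11 steps (1 to 21); 5, 9, 12 and 16 are purchased.

Steps most likely to fail:

1. Step 11. The water-insoluble, air- and light-sensitive substrate may not reach the membrane-bound active site, or turnover may stall after the first ring closure. The fallback gives up the enzyme and moves C1–C6 bond formation to the C20 stage; it sets out from diester 13. Brønsted acid cyclisation of the pseudoionone to β-ionone type (H2SO4/AcOH, 0 °C) would protonate the isopropenyl group and close the ring onto the chain alkene, the electron-poor side-arm enoate not competing, to give the cyclohexene diester F1 after separation from double-bond isomers. Reduction with i-Bu2AlH would give the cyclohexene diol F2, and PPh3·HBr in MeOH the cyclic C20 phosphonium bromide F3. With NaOMe this forms the cyclic ylide F4, which condenses with dialdehyde 16 through the cyclic C30 hydroxy aldehyde F5 and, after thermal Z to E equilibration, comes back to the route at target 21.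

2. Step 2. The olefination of a methyl ketone may show insufficient E/Z selectivity at the later C5=C6 bond, which cannot be corrected afterwards, and separation may cost much material. The fallback replaces carbonyl olefination by alkyne carbometalation and sets out from ketone 4. Kinetic enolisation on the methyl side with LiN(i-Pr)2 (THF, −78 °C) and trapping with ClP(O)(OEt)2 would give the enol phosphate F6, which further LiN(i-Pr)2 (2.2 equiv) eliminates to the terminal alkyne F7. Syn methylalumination with AlMe3 and Cp2ZrCl2 (CH2Cl2, water-accelerated, −20 °C to spare the acetal; Negishi carboalumination) would give the alkenylalane F8 with methyl and aluminium cis, and quenching with ethyl chloroformate comes back at enoate 6 as the E isomer only.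

3. Step 9. Chemoselectivity between the two allylic hydroxyls may be lost, or the geometry at C5=C6 may scramble through the delocalised cation. The fallback differentiates the hydroxyls by a protecting group and sets out from aldehyde 11. Wittig reaction with 2-(triphenylphosphoranylidene)propanal would give the enal ester F9, and NaBH4/CeCl3·7H2O (MeOH, 0 °C) would reduce only the aldehyde to the hydroxy ester F10. Silylation with t-BuPh2SiCl and imidazole would give the silyl ether ester F11, and i-Bu2AlH the silyl ether trienol F12, which now carries a single free hydroxyl. PPh3·HBr would then give the silyl-protected phosphonium bromide F13; NaOMe converts it to the silyl-protected ylide F14, which reacts with dialdehyde 16 through the silyl-protected C30 aldehyde F15 to the bis-silyl flavuxanthin F16. Bu4NF in THF comes back to the route at flavuxanthin 19.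

**Further compounds**

F1 | step 11 | ethyl (2E,4E)-5-[(5R)-5-[(2E)-4-ethoxy-3-methyl-4-oxobut-2-en-1-yl]-2,6,6-trimethylcyclohex-1-en-1-yl]-3-methylpenta-2,4-dienoate | CCOC(=O)/C=C(C)/C=C/C1=C(C)CC[C@H](C/C=C(\C)C(=O)OCC)C1(C)C
F2 | step 11 | (2E,4E)-5-[(5R)-5-[(2E)-4-hydroxy-3-methylbut-2-en-1-yl]-2,6,6-trimethylcyclohex-1-en-1-yl]-3-methylpenta-2,4-dien-1-ol | OC/C=C(C)/C=C/C1=C(C)CC[C@H](C/C=C(\C)CO)C1(C)C
F3 | step 11 | [(2E,4E)-5-[(5R)-5-[(2E)-4-hydroxy-3-methylbut-2-en-1-yl]-2,6,6-trimethylcyclohex-1-en-1-yl]-3-methylpenta-2,4-dien-1-yl]triphenylphosphonium bromide | c1ccccc1[P+](c1ccccc1)(c1ccccc1)C/C=C(C)/C=C/C1=C(C)CC[C@H](C/C=C(\C)CO)C1(C)C.[Br-]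
F4 | step 11 | [(2E,4E)-5-[(5R)-5-[(2E)-4-hydroxy-3-methylbut-2-en-1-yl]-2,6,6-trimethylcyclohex-1-en-1-yl]-3-methylpenta-2,4-dien-1-ylidene]triphenylphosphorane | c1ccccc1P(c1ccccc1)(c1ccccc1)=C/C=C(C)/C=C/C1=C(C)CC[C@H](C/C=C(\C)CO)C1(C)C
F5 | step 11 | (2E,4E,6E,8E,10E,12E)-13-[(5R)-5-[(2E)-4-hydroxy-3-methylbut-2-en-1-yl]-2,6,6-trimethylcyclohex-1-en-1-yl]-2,7,11-trimethyltrideca-2,4,6,8,10,12-hexaenal | O=C/C(C)=C/C=C/C=C(C)/C=C/C=C(C)/C=C/C1=C(C)CC[C@H](C/C=C(\C)CO)C1(C)C
F6 | step 2 | diethyl (5R)-7,7-dimethoxy-5-(prop-1-en-2-yl)hept-1-en-2-yl phosphate | C=C(OP(=O)(OCC)OCC)CC[C@H](CC(OC)OC)C(C)=C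
F7 | step 2 | (5R)-7,7-dimethoxy-5-(prop-1-en-2-yl)hept-1-yne | C#CCC[C@H](CC(OC)OC)C(C)=C
F8 | step 2 | [(1E,5R)-7,7-dimethoxy-2-methyl-5-(prop-1-en-2-yl)hept-1-en-1-yl]dimethylalane | C[Al](C)/C=C(\C)CC[C@H](CC(OC)OC)C(C)=C
F9 | step 9 | ethyl (2E,4E,6E,10R,12E)-3,7,13-trimethyl-14-oxo-10-(prop-1-en-2-yl)tetradeca-2,4,6,12-tetraenoate | CCOC(=O)/C=C(C)/C=C/C=C(\C)CC[C@H](C/C=C(\C)C=O)C(C)=C
F10 | step 9 | ethyl (2E,4E,6E,10R,12E)-14-hydroxy-3,7,13-trimethyl-10-(prop-1-en-2-yl)tetradeca-2,4,6,12-tetraenoate | CCOC(=O)/C=C(C)/C=C/C=C(\C)CC[C@H](C/C=C(\C)CO)C(C)=C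
F11 | step 9 | ethyl (2E,4E,6E,10R,12E)-14-[(tert-butyldiphenylsilyl)oxy]-3,7,13-trimethyl-10-(prop-1-en-2-yl)tetradeca-2,4,6,12-tetraenoate | CCOC(=O)/C=C(C)/C=C/C=C(\C)CC[C@H](C/C=C(\C)CO[Si](c1ccccc1)(c1ccccc1)C(C)(C)C)C(C)=C
F12 | step 9 | (2E,4E,6E,10R,12E)-14-[(tert-butyldiphenylsilyl)oxy]-3,7,13-trimethyl-10-(prop-1-en-2-yl)tetradeca-2,4,6,12-tetraen-1-ol | OC/C=C(C)/C=C/C=C(\C)CC[C@H](C/C=C(\C)CO[Si](c1ccccc1)(c1ccccc1)C(C)(C)C)C(C)=C
F13 | step 9 | [(2E,4E,6E,10R,12E)-14-[(tert-butyldiphenylsilyl)oxy]-3,7,13-trimethyl-10-(prop-1-en-2-yl)tetradeca-2,4,6,12-tetraen-1-yl]triphenylphosphonium bromide | c1ccccc1[P+](c1ccccc1)(c1ccccc1)C/C=C(C)/C=C/C=C(\C)CC[C@H](C/C=C(\C)CO[Si](c1ccccc1)(c1ccccc1)C(C)(C)C)C(C)=C.[Br-]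
F14 | step 9 | [(2E,4E,6E,10R,12E)-14-[(tert-butyldiphenylsilyl)oxy]-3,7,13-trimethyl-10-(prop-1-en-2-yl)tetradeca-2,4,6,12-tetraen-1-ylidene]triphenylphosphorane | c1ccccc1P(c1ccccc1)(c1ccccc1)=C/C=C(C)/C=C/C=C(\C)CC[C@H](C/C=C(\C)CO[Si](c1ccccc1)(c1ccccc1)C(C)(C)C)C(C)=C
F15 | step 9 | (2E,4E,6E,8E,10E,12E,14E,18R,20E)-22-[(tert-butyldiphenylsilyl)oxy]-2,7,11,15,21-pentamethyl-18-(prop-1-en-2-yl)docosa-2,4,6,8,10,12,14,20-octaenal | O=C/C(C)=C/C=C/C=C(C)/C=C/C=C(C)/C=C/C=C(C)/CC[C@H](C/C=C(\C)CO[Si](c1ccccc1)(c1ccccc1)C(C)(C)C)C(C)=C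
F16 | step 9 | (2R,2′R)-all-E-flavuxanthin bis(tert-butyldiphenylsilyl) ether | C=C(C)[C@@H](C/C=C(\C)CO[Si](c1ccccc1)(c1ccccc1)C(C)(C)C)CC/C(C)=C/C=C/C(C)=C/C=C/C(C)=C/C=C/C=C(C)/C=C/C=C(C)/C=C/C=C(C)/CC[C@H](C/C=C(\C)CO[Si](c1ccccc1)(c1ccccc1)C(C)(C)C)C(C)=C
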